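Subtraction is the easy step: whatever a reading shows as neither substrate nor product has gone somewhere else, and we call that the missing share.

| setting | Tuesday's | Monday's | Thursday's | flask |
|---|---|---|---|---|
| substrate | 0.050 M | 0.050 M | 0.050 M | 0.050 M |
| reagent | 1.2 equiv | 1.9 equiv | 2.5 equiv | 2.50 equiv |
| free catalyst | 0.2 mol% | 0.2 mol% | 0.3 mol% | 0.2 mol% |
| remark | run made earlier | run made earlier | run made earlier |  |

| run | time / h | product / % | substrate / % |
|---|---|---|---|
| Tuesday's | 0.500 | 10.3 | 45.6 |
| Tuesday's | 0.833 | 14.8 | 27.7 |
| Tuesday's | 1.50 | 20.1 | 9.1 |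
| Tuesday's | 3.00 | 22.5 | 4.8 |
| Tuesday's | 6.00 | 28.7 | 4.3 |
| Monday's | 0.500 | 13.2 | 45.8 |
| Monday's | 0.833 | 14.5 | 25.6 |
| Monday's | 1.50 | 23.1 | 11.9 |
| Monday's | 3.00 | 23.6 | 4.5 |
| Monday's | 6.00 | 27.5 | 3.7 |
| Thursday's | 1.33 | 27.5 | 10.9 |
| Thursday's | 2.50 | 28.1 | 4.6 |
| Thursday's | 4.00 | 33.0 | 4.0 |
| Thursday's | 5.00 | 35.1 | 2.5 |
| Thursday's | 6.00 | 33.5 | 4.4 |

(scatter of a reading: 1 percentage point)

- what has gone from substrate into another species counts as reacted, even if it can come back

* apparent order in free catalyst when 50% of the substrate are converted (percent change of the rate of making product for one percent more free catalyst charged)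

We read the last row of each table, taken at 6.00 h. Thursday's run shows 33.5% product and 4.4% substrate, so its product over its missing share is 0.539. We call this ratio of amounts at one time the split.

Tuesday's row gives 0.428 at 1.2 equiv of reagent, and Monday's gives 0.400 at 1.9 equiv. With readings good to 1 percentage point, we read no clear reagent effect and take their mean, 0.414, for the flask, which has Monday's catalyst loading and Thursday's reagent.

In Monday's run, product is the smaller branch, 27.5% against 68.8% missing. We therefore assume that the missing branch does not change with catalyst and reckon product as the correction to it. Going from 0.2 mol% to 0.3 mol% then raises the split by 1.30, so our order is 0.653. This is a whole-run average, which we take for 50% conversion.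

The forecast says 0.95, higher than our figure, on the ground of “a factor of about 1.5 for 1.5× catalyst, which implies first order”.

The simulation gives 0.68, from this scheme:

    substrate ⇌ dormant form (K = 16.0, k = 3.50 × 10⁻⁴ /s)
    substrate + free catalyst → catalyst intermediate A (k = 19.0 /M/s)
    reagent + catalyst intermediate A ⇌ catalyst intermediate B (K = 4.00 /M, k = 5.50 /M/s)
    free catalyst + by-product ⇌ idle complex, settled at all times (K = 1600 /M)
    catalyst intermediate B → by-product + catalyst intermediate C (k = 0.740 /s)
    catalyst intermediate C → free catalyst + product (k = 0.0960 /s)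

At 0.600 h in the flask, the idle complex holds 63.2% of the catalyst charged and free catalyst holds 5.33%. At 6.00 h, the flask's 28.3% product and 3.50% substrate give a split of 0.415. Set against Thursday's split of 0.539, at 0.3 mol% of catalyst against the flask's 0.2 mol%, it gives an order of 0.645.

The readings were computed for an exercise.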